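The numbers in the tables were generated by integration for substances that don't exist.

Look through the runs made earlier for a concentration that stays level as the charges change; I began there.

| flask | starting material | second substrate | third substrate | solid reagent | temperature | remark | time |
|---|---|---|---|---|---|---|---|
| beta | 0.20 M | 0.50 equiv | 1 equiv | 0.40 equiv | 55 °C | run made earlier |  |
| zeta | 0.20 M | 0.50 equiv | 1 equiv | 1.6 equiv | 80 °C | run made earlier |  |
| theta | 0.30 M | 0.50 equiv | 1 equiv | 0.80 equiv | 55 °C | run made earlier |  |
| summer | 0.20 M | 0.500 equiv | 1.00 equiv | 0.800 equiv | 100 °C |  | 80 min |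
| noon | 0.20 M | 0.500 equiv | 1.00 equiv | 0.800 equiv | 60 °C |  | 80 min |
| spring | 0.20 M | 0.500 equiv | 1.00 equiv | 0.800 equiv | 80 °C |  | 80 min |
| winter | 0.20 M | 0.500 equiv | 1.00 equiv | 0.800 equiv |  | at 60 °C until 25 min, from then on at 100 °C | 80 min |

| run | time / min | target / % | starting material / % |
|---|---|---|---|
| beta | 60.0 | 1.3 | 100.0 |
| beta | 90.0 | 1.0 | 99.7 |
| beta | 150 | 1.3 | 99.0 |
| beta | 240 | 1.5 | 98.6 |
| beta | 300 | 2.0 | 97.4 |
| beta | 480 | 4.1 | 95.7 |
| beta | 720 | 5.1 | 95.2 |
| zeta | 15.0 | 1.6 | 99.7 |
| zeta | 25.0 | 1.9 | 99.3 |
| zeta | 40.0 | 1.8 | 97.8 |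
| zeta | 60.0 | 2.7 | 95.7 |
| zeta | 80.0 | 5.6 | 94.9 |
| zeta | 150 | 7.5 | 91.9 |
| zeta | 240 | 12.5 | 87.6 |
| theta | 150 | 0.8 | 98.5 |
| theta | 300 | 1.6 | 97.6 |
| theta | 480 | 3.0 | 96.8 |
| theta | 600 | 4.0 | 96.4 |
| theta | 720 | 5.2 | 94.9 |

(readings scatter by 0.5 percentage points)

- solid reagent is a solid; its amount is given per volume of the solution
- the earlier runs were read with a standard deviation of 0.5 percentage points
- candidate steps: third substrate + partner -> third product; starting material + partner -> target; second substrate + partner -> second product; 2 third substrate -> self-condensation product; solid reagent <-> partner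
- at the start none of the solid reagent is in solution

1. the best flask by amount of target, in percent of the starting material charged; "all alike" if 1.5 percentage points covers them all (summer / noon / spring / winter / all alike)
2. amount of target at the end, in percent of the starting material charged, summer
3. amount of target at the end, in percent of the starting material charged, noon
4. amount of target at the end, in percent of the starting material charged, spring
5. amount of target at the end, in percent of the starting material charged, winter

1. Theta held 3.00 times the solid reagent of beta per volume, and more starting material, yet at 55 °C the share of remaining starting material turned to target per minute read 7.42 × 10⁻⁵ min⁻¹ in theta and 7.27 × 10⁻⁵ min⁻¹ in beta, so I took [partner] as held at one level while solid remained, which makes the rate pseudo-first-order in starting material.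

2. Zeta's last reading gave 5.56 × 10⁻⁴ min⁻¹ at 80 °C, and I named this the buffered rate constant κ, the share of remaining starting material becoming target each minute; against beta it gave me an apparent activation energy of 78.4 kJ mol⁻¹.

3. In my reckoning summer started at κ = 0.00233 min⁻¹, and the falling starting material slowed it by a factor of 0.830 by the end, or 0.912 averaged over the run, so I expected 17.0%; I set the factor from [partner] at 1 while solid lasted, though zeta was run at 80 °C, not at 100 °C.

4. With κ = 1.12 × 10⁻⁴ min⁻¹ at 60 °C, I reckoned 0.891% for noon and 4.35% for spring. Winter came to 12.3%, its cold stretch adding hardly any of the turnover.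

5. The forecast judged that “the partner level appears buffered” and named summer best, with 15% (9% to 22%) there, 10.5% for winter, 4% for spring and 0.8% for noon, each below my figure.

The best flask was summer with 15.3%, then winter with 11.0%, spring with 4.26% and noon with 0.908%.

    third substrate + partner → third product (k = 0.00450 L mol⁻¹ s⁻¹, Ea = 80.0 kJ mol⁻¹)
    starting material + partner → target (k = 0.00450 L mol⁻¹ s⁻¹, Ea = 78.0 kJ mol⁻¹)
    second substrate + partner → second product (k = 0.0210 L mol⁻¹ s⁻¹, Ea = 82.0 kJ mol⁻¹)
    2 third substrate → self-condensation product (k = 0.00120 L mol⁻¹ s⁻¹, Ea = 63.0 kJ mol⁻¹)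
    solid reagent ⇌ partner, rate k5*(cs5 - [partner]) while solid is left; crystals form when [partner] > cs5 (solubility = 8.80 mM, k = 0.0200 s⁻¹)
    (constants at 100 °C)

At 80.0 min summer still held 32.2% of its solid reagent charge as solid, with [partner] at 0.00800 M against 0.00873 M in noon. Read back from summer's result, κ was 0.00207 min⁻¹, less than my 0.00233 min⁻¹. Carried from zeta to the flask like noon kept at 85 °C, κ is 8.08 × 10⁻⁴ min⁻¹, which reckons to 6.26%, and that flask gave 6.03%.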